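**Strategy.** In each half of the dimer, the ring oxygen O1 on C2 of the pyranone ring and the γ-lactone oxygen on the neighbouring carbinol carbon sit on adjacent carbons, the imprint of a trisubstituted epoxide that a phenol has entered at its fully substituted carbon. The route therefore rests on one acid-catalysed, two-directional cascade: each C8a phenol opens its epoxide with inversion (pyran ring, C2 stereocentre) and the alcohol set free lactonises onto the γ-methyl ester, closing four rings. The precursor is a C2-symmetric 6,6′-biaryl carrying, on each ring, a free C8a phenol, a C5 methyl ether and a 2-arylallyl arm ending in a silyloxymethyl epoxy ester; the exocyclic methylene stands in for the C4 ketone.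

Key step: step 14

Remark: the tetrahydropyranyl acetal carbons are not stereodefined (15 and 16 are racemic, 17–20 are diastereomer mixtures; the acetals leave in step 13), and acid 1 is taken as commercial (otherwise one regioselective mono-esterification from (S)-methylsuccinic acid).

**Route**

Step 1
Reactants: 1 (S)-4-methoxy-2-methyl-4-oxobutanoic acid; 2 tributyltin hydride
Product: 4 methyl (3S)-3-methyl-4-oxobutanoate, via acid chloride 3 (not isolated)
Conditions: (COCl)2, DMF (cat.), CH2Cl2, 0 °C → rt, evaporate; then 2, Pd(PPh3)4 (1 mol%), toluene, rt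
Reagents that add atoms: none
Why: Oxalyl chloride gives the acyl chloride without base, and the palladium-catalysed tin hydride reduction of acyl chlorides (a Rosenmund-type reduction through an acylpalladium hydride) stops at the aldehyde and spares the methyl ester, so the chiral-pool α-stereocentre should be kept.

Step 2
Reactants: 4 methyl (3S)-3-methyl-4-oxobutanoate
Product: 6 (3S)-3-methylpent-4-ynoic acid, via alkynyl methyl ester 5 (not isolated)
Conditions: dimethyl (1-diazo-2-oxopropyl)phosphonate, K2CO3, MeOH, 0 °C → rt; then LiOH, H2O, rt; HCl to pH 2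
Reagents that add atoms: dimethyl (1-diazo-2-oxopropyl)phosphonate CC(=O)C(=[N+]=[N-])P(=O)(OC)OC; lithium hydroxide [Li+].[OH-]
Why: Ohira–Bestmann homologation (Seyferth–Gilbert type) converts the aldehyde into the terminal alkyne at 0 °C before α-epimerisation can compete, and saponification in the same pot turns the ester into a carboxylate that is inert in the acetylide step that follows.

Step 3
Reactants: 6 (3S)-3-methylpent-4-ynoic acid
Product: 7 (3S)-6-hydroxy-3-methylhex-4-ynoic acid
Conditions: n-BuLi (2.1 equiv), THF, −78 → 0 °C; (CH2O)n, 0 °C → rt; aq. HCl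
Reagents that add atoms: formaldehyde (as paraformaldehyde) C=O
Why: The carboxylate–acetylide dianion adds to formaldehyde through its acetylide carbon (acetylide hydroxymethylation), while the carboxylate is neither attacked nor enolised at low temperature with only two equivalents of base.

Step 4
Reactants: 7 (3S)-6-hydroxy-3-methylhex-4-ynoic acid
Product: 8 methyl (3S)-6-hydroxy-3-methylhex-4-ynoate
Conditions: TMSCHN2, toluene/MeOH, 0 °C
Reagents that add atoms: (trimethylsilyl)diazomethane C[Si](C)(C)C=[N+]=[N-]
Why: Diazoalkane esterification methylates the carboxylic acid selectively over the propargylic alcohol and restores the ester that must acylate in the key step.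

Step 5
Reactants: 8 methyl (3S)-6-hydroxy-3-methylhex-4-ynoate; 2 tributyltin hydride
Product: 9 methyl (3S,4E)-6-hydroxy-3-methyl-5-(tributylstannyl)hex-4-enoate
Conditions: PdCl2(PPh3)2 (2 mol%), THF, 0 °C, slow addition of 2
Reagents that add atoms: none
Why: Palladium-catalysed hydrostannation adds H and Sn syn across the alkyne with tin at the carbon next to the hydroxymethyl group and away from the branched propargylic carbon, which places H cis to Sn and so fixes the later (Z) geometry.

Step 6
Reactants: 9 methyl (3S,4E)-6-hydroxy-3-methyl-5-(tributylstannyl)hex-4-enoate; 10 2,3-dibromopropene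
Product: 11 methyl (3S,4Z)-7-bromo-5-(hydroxymethyl)-3-methylocta-4,7-dienoate
Conditions: Pd2(dba)3 (2.5 mol%), P(2-furyl)3 (10 mol%), NMP, rt; 10 in excess
Reagents that add atoms: none
Why: Stille coupling at the allylic C–Br bond of 10 (through a π-allylpalladium species) proceeds with retention of alkene geometry, and the vinylic C–Br bond of the product is far less reactive toward zerovalent palladium.

Step 7
Reactants: 11 methyl (3S,4Z)-7-bromo-5-(hydroxymethyl)-3-methylocta-4,7-dienoate
Product: 12 methyl (3S)-3-[(2R,3S)-3-(2-bromoprop-2-en-1-yl)-3-(hydroxymethyl)oxiran-2-yl]butanoate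
Conditions: Ti(OiPr)4 (1.0 equiv), L-(+)-diethyl tartrate (1.2 equiv), t-BuOOH, 4 Å MS, CH2Cl2, −20 °C
Reagents that add atoms: tert-butyl hydroperoxide CC(C)(C)OO
Why: In this Katsuki–Sharpless asymmetric epoxidation L-(+)-tartrate delivers oxygen to the face that makes the quaternary carbon (S) and the CH carbon (R), which is also the face favoured by allylic 1,3-strain (syn to the C-methyl group in the H-eclipsed conformer), so reagent and substrate control should be matched, and the electron-poor bromoalkene is inert.

Step 8
Reactants: 12 methyl (3S)-3-[(2R,3S)-3-(2-bromoprop-2-en-1-yl)-3-(hydroxymethyl)oxiran-2-yl]butanoate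
Product: 13 methyl (3S)-3-[(2R,3S)-3-(2-bromoprop-2-en-1-yl)-3-({[tert-butyl(dimethyl)silyl]oxy}methyl)oxiran-2-yl]butanoate
Conditions: TBSCl, imidazole, DMF, rt
Reagents that add atoms: tert-butyldimethylsilyl chloride CC(C)(C)[Si](C)(C)Cl
Why: Silylation of the primary alcohol (silyl ether formation) removes the acidic proton before the organozinc coupling and keeps the hydroxymethyl group inert in the cascade.

Step 9
Reactants: 14 4-bromo-3-methoxyphenol
Product: 15 2-(4-bromo-3-methoxyphenoxy)oxane
Conditions: 3,4-dihydro-2H-pyran, pyridinium p-toluenesulfonate (cat.), CH2Cl2, rt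
Reagents that add atoms: 3,4-dihydro-2H-pyran C1CCOC=C1
Why: Acid-catalysed acetalisation marks the future C8a oxygen with a base-stable, metalation-directing group that can later be removed beside the C5 methyl ether, which two methyl ethers would not allow.

Step 10
Reactants: 15 2-(4-bromo-3-methoxyphenoxy)oxane
Product: 16 2-[2-methoxy-4-(oxan-2-yloxy)phenyl]-4,4,5,5-tetramethyl-1,3,2-dioxaborolane
Conditions: bis(pinacolato)diboron, PdCl2(dppf) (3 mol%), KOAc, dioxane, 80 °C
Reagents that add atoms: bis(pinacolato)diboron CC1(C)OB(OC1(C)C)B1OC(C)(C)C(C)(C)O1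
Why: Miyaura borylation (insertion of zerovalent palladium into the aryl C–Br bond, then acetate-assisted transmetalation from the diboron) converts one portion of 15 into the nucleophilic coupling partner, and the weak base leaves the acetal alone and should suppress premature biaryl formation.

Step 11
Reactants: 15 2-(4-bromo-3-methoxyphenoxy)oxane; 16 2-[2-methoxy-4-(oxan-2-yloxy)phenyl]-4,4,5,5-tetramethyl-1,3,2-dioxaborolane
Product: 17 2,2′-dimethoxy-4,4′-bis(oxan-2-yloxy)-1,1′-biphenyl
Conditions: Pd(PPh3)4 (3 mol%), K2CO3 (3 equiv), dioxane/H2O, 85 °C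
Reagents that add atoms: none
Why: Suzuki–Miyaura cross-coupling of the aryl bromide with its own pinacol boronate, one molecule of each, forms the symmetrical biaryl bond para to each protected phenol (the future C6–C6′ bond), and with only one ortho substituent on each partner transmetalation and reductive elimination should be fast.

Step 12
Reactants: 17 2,2′-dimethoxy-4,4′-bis(oxan-2-yloxy)-1,1′-biphenyl; 13 silyl-protected epoxy vinyl bromide
Product: 20 biaryl bis(epoxy ester) bis(tetrahydropyranyl ether), via 3,3′-dilithiobiaryl 18 (not isolated), via 3,3′-bis(chlorozincio)biaryl 19 (not isolated)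
Conditions: n-BuLi (2.3 equiv), THF, 0 °C → rt; ZnCl2 (2.4 equiv), 0 °C → rt; 13 (2.2 equiv), Pd2(dba)3 (2.5 mol%), SPhos (10 mol%), THF, 45 °C
Reagents that add atoms: none
Why: Directed ortho-metalation removes on each ring the proton flanked by the methoxy and acetal oxygens, transmetalation gives an arylzinc that tolerates ester, epoxide and silyl ether, and Negishi coupling with the vinyl bromide under a bulky biarylphosphine–palladium catalyst forms both hindered aryl–vinyl bonds.

Step 13
Reactants: 20 biaryl bis(epoxy ester) bis(tetrahydropyranyl ether)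
Product: 21 biaryl bis(2-arylallyl epoxy ester) with free C8a phenols
Conditions: pyridinium p-toluenesulfonate (0.2 equiv), MeOH/CH2Cl2, 0 °C → rt; NaHCO3 quench
Reagents that add atoms: none
Why: Aryl tetrahydropyranyl acetals undergo acid-catalysed acetal exchange with methanol far faster than the neopentyl-type silyl ethers are cleaved or the trisubstituted epoxides are solvolysed, so only the two C8a phenols should be freed.

Step 14
Reactants: 21 biaryl bis(2-arylallyl epoxy ester) with free C8a phenols
Product: 23 bis(4-methylenechroman) bis-lactone, via bis(hydroxy ester) chroman 22 (not isolated)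
Conditions: (1S)-(+)-camphor-10-sulfonic acid (0.3 equiv), 4 Å MS, CH2Cl2 (0.01 M), 0 °C → rt
Reagents that add atoms: none
Why: Camphorsulfonic acid activates each epoxide and polarises its C–O bond to the tertiary carbon, which the ortho phenol attacks from the rear in a 6-exo-tet closure (pyran ring, O1–C2); the closest known reaction type is the acid-catalysed 6-exo opening of trisubstituted epoxides by tethered phenols to give 2,2-disubstituted chromans. The secondary alcohol released on the former epoxide CH carbon then acylates onto the γ-methyl ester in a 5-exo-trig lactonisation with loss of methanol (lactone ring), so four rings form in one flask through hydroxy ester 22. Each C2 stereocentre is set by stereospecific inversion at the (S) tertiary epoxide carbon installed in step 7, giving (R) in 23 (the later (S) of the ester series), while the carbinol carbon keeps its C–O bond and (R) configuration and the C-methyl centre is untouched. The step needs 6-exo attack at the tertiary carbon rather than 7-endo attack at the secondary carbon or participation of the ester carbonyl, and no free cation; the five-atom tether, the tertiary site that best carries positive charge, the reversibility of O-methyl lactonium formation under anhydrous conditions and the weak acid at low temperature should secure this. The exocyclic methylene removes the β-elimination pathway a C4 ketone would open and, twisted out of conjugation by its two ortho substituents, should survive the weak acid.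

Step 15
Reactants: 23 bis(4-methylenechroman) bis-lactone
Product: 24 bis(chroman-4-one) bis-lactone bis(silyl ether)
Conditions: OsO4 (5 mol%), NaIO4, 2,6-lutidine, dioxane/H2O, rt
Reagents that add atoms: sodium periodate [Na+].[O-]I(=O)(=O)=O (oxygen relayed through OsO4)
Why: Lemieux–Johnson oxidation (osmium-catalysed dihydroxylation, then periodate cleavage) unveils both C4 ketones right after the cascade without ozone, which could attack the electron-rich biaryl, and removes the acid-sensitive alkenes before any acidic step.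

Step 16
Reactants: 24 bis(chroman-4-one) bis-lactone bis(silyl ether)
Product: 25 bis(2-hydroxymethylchroman-4-one) bis-lactone
Conditions: HF·pyridine, pyridine, THF, 0 °C → rt
Reagents that add atoms: none
Why: Fluoride-mediated desilylation under buffered acidic conditions frees the primary alcohols without the strong base that could open the β-aryloxy ketones by elimination.

Step 17
Reactants: 25 bis(2-hydroxymethylchroman-4-one) bis-lactone
Product: 26 bis(chroman-4-one-2-carboxylic acid) bis-lactone
Conditions: TEMPO ((2,2,6,6-tetramethylpiperidin-1-yl)oxyl, cat.), PhI(OAc)2, MeCN/H2O, rt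
Reagents that add atoms: water O
Why: Oxoammonium-catalysed oxidation takes each primary alcohol through the aldehyde hydrate to the carboxylic acid under near-neutral conditions, and C2 is quaternary so it cannot epimerise.

Step 18
Reactants: 26 bis(chroman-4-one-2-carboxylic acid) bis-lactone
Product: 27 dimethyl ester of 26 (5,5′-dimethoxy bis-lactone)
Conditions: TMSCHN2, toluene/MeOH, 0 °C
Reagents that add atoms: (trimethylsilyl)diazomethane C[Si](C)(C)C=[N+]=[N-]
Why: Diazoalkane esterification methylates the hindered tertiary acids under neutral conditions that leave ketones and lactones alone.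

Step 19
Reactants: 27 5,5′-dimethoxy bis-lactone dimethyl ester
Product: 28 5,5′-dihydroxy bis-lactone dimethyl ester
Conditions: BCl3, CH2Cl2, −78 → 0 °C; aqueous MeOH quench
Reagents that add atoms: none
Why: Boron trichloride chelates between each C4 carbonyl and the peri C5 methoxy group and cleaves only that aryl methyl ether (chelation-assisted Lewis-acid demethylation), leaving methyl esters and lactones intact at low temperature.

Step 20
Reactants: 28 5,5′-dihydroxy bis-lactone dimethyl ester
Product: 29 target CNP0517857.1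
Conditions: LiOH (3.0 equiv), THF/H2O, 0 °C, partial conversion; 0.1 M HCl to pH 4–5 at 0 °C
Reagents that add atoms: water O
Why: In this saponification the γ-lactone carbonyl should be attacked by hydroxide faster than the hindered tertiary methyl esters, the phenols are deprotonated first and so disfavour enolisation of the chromanones, and because 28 is C2-symmetric opening either lactone gives the same hydroxy acid, with unreacted 28 recoverable.

**Compound list**

1 | (S)-4-methoxy-2-methyl-4-oxobutanoic acid ((S)-2-methylsuccinic acid 4-methyl ester) | OC(=O)[C@@H](C)CC(=O)OC | starting material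
2 | tributyltin hydride | CCCC[SnH](CCCC)CCCC | starting material
3 | methyl (3S)-4-chloro-3-methyl-4-oxobutanoate | ClC(=O)[C@@H](C)CC(=O)OC | intermediate (not isolated)
4 | methyl (3S)-3-methyl-4-oxobutanoate | O=C[C@@H](C)CC(=O)OC | intermediate
5 | methyl (3S)-3-methylpent-4-ynoate | C#C[C@@H](C)CC(=O)OC | intermediate (not isolated)
6 | (3S)-3-methylpent-4-ynoic acid | C#C[C@@H](C)CC(=O)O | intermediate
7 | (3S)-6-hydroxy-3-methylhex-4-ynoic acid | OCC#C[C@@H](C)CC(=O)O | intermediate
8 | methyl (3S)-6-hydroxy-3-methylhex-4-ynoate | OCC#C[C@@H](C)CC(=O)OC | intermediate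
9 | methyl (3S,4E)-6-hydroxy-3-methyl-5-(tributylstannyl)hex-4-enoate (H cis to Sn, CH2OH cis to the chain) | OC/C(=C\[C@@H](C)CC(=O)OC)[Sn](CCCC)(CCCC)CCCC | intermediate
10 | 2,3-dibromopropene | C=C(Br)CBr | starting material
11 | methyl (3S,4Z)-7-bromo-5-(hydroxymethyl)-3-methylocta-4,7-dienoate | OC/C(=C\[C@@H](C)CC(=O)OC)CC(Br)=C | intermediate
12 | methyl (3S)-3-[(2R,3S)-3-(2-bromoprop-2-en-1-yl)-3-(hydroxymethyl)oxiran-2-yl]butanoate | C=C(Br)C[C@@]1(CO)O[C@@H]1[C@@H](C)CC(=O)OC | intermediate
13 | methyl (3S)-3-[(2R,3S)-3-(2-bromoprop-2-en-1-yl)-3-({[tert-butyl(dimethyl)silyl]oxy}methyl)oxiran-2-yl]butanoate | C=C(Br)C[C@@]1(CO[Si](C)(C)C(C)(C)C)O[C@@H]1[C@@H](C)CC(=O)OC | intermediate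
14 | 4-bromo-3-methoxyphenol | COc1cc(O)ccc1Br | starting material
15 | 2-(4-bromo-3-methoxyphenoxy)oxane | COc1cc(OC2CCCCO2)ccc1Br | intermediate
16 | 2-[2-methoxy-4-(oxan-2-yloxy)phenyl]-4,4,5,5-tetramethyl-1,3,2-dioxaborolane | COc1cc(OC2CCCCO2)ccc1B1OC(C)(C)C(C)(C)O1 | intermediate
17 | 2,2′-dimethoxy-4,4′-bis(oxan-2-yloxy)-1,1′-biphenyl | COc1cc(OC2CCCCO2)ccc1-c1ccc(OC2CCCCO2)cc1OC | intermediate
18 | 3,3′-dilithio derivative of 17 (lithium between OMe and the acetal oxygen on each ring) | COc1c([Li])c(OC2CCCCO2)ccc1-c1ccc(OC2CCCCO2)c([Li])c1OC | intermediate (not isolated)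
19 | 3,3′-bis(chlorozincio) derivative of 17 | COc1c([Zn]Cl)c(OC2CCCCO2)ccc1-c1ccc(OC2CCCCO2)c([Zn]Cl)c1OC | intermediate (not isolated)
20 | 17 carrying at C3 and C3′ a prop-1-en-2-yl group whose CH2 is bonded to the quaternary (S) carbon of an oxirane bearing CH2OTBS, the oxirane CH carbon (R) carrying the (S)-CH(CH3)CH2CO2Me chain | COc1c(C(=C)C[C@@]2(CO[Si](C)(C)C(C)(C)C)O[C@@H]2[C@@H](C)CC(=O)OC)c(OC3CCCCO3)ccc1-c1ccc(OC3CCCCO3)c(C(=C)C[C@@]2(CO[Si](C)(C)C(C)(C)C)O[C@@H]2[C@@H](C)CC(=O)OC)c1OC | intermediate
21 | key-step precursor: 20 with both acetals replaced by free phenols (2,2′-dimethoxybiphenyl-4,4′-diol core) | COc1c(C(=C)C[C@@]2(CO[Si](C)(C)C(C)(C)C)O[C@@H]2[C@@H](C)CC(=O)OC)c(O)ccc1-c1ccc(O)c(C(=C)C[C@@]2(CO[Si](C)(C)C(C)(C)C)O[C@@H]2[C@@H](C)CC(=O)OC)c1OC | intermediate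
22 | (2R,2′R)-6,6′-bi(4-methylenechroman) with 5-OMe, 2-CH2OTBS and a (1R,2S)-1-hydroxy-4-methoxy-2-methyl-4-oxobutyl chain at each C2 | CC(C)(C)[Si](C)(C)OC[C@@]1([C@H](O)[C@@H](C)CC(=O)OC)CC(=C)c2c(ccc(-c3ccc4c(c3OC)C(=C)C[C@@](CO[Si](C)(C)C(C)(C)C)([C@H](O)[C@@H](C)CC(=O)OC)O4)c2OC)O1 | intermediate (not isolated)
23 | key-step product: (2R,2′R)-5,5′-dimethoxy-4,4′-dimethylene-2,2′-bis({[tert-butyl(dimethyl)silyl]oxy}methyl)-2,2′-bis[(2R,3S)-3-methyl-5-oxooxolan-2-yl]-6,6′-bichroman | CC(C)(C)[Si](C)(C)OC[C@@]1([C@@H]5OC(=O)C[C@@H]5C)CC(=C)c2c(ccc(-c3ccc4c(c3OC)C(=C)C[C@@](CO[Si](C)(C)C(C)(C)C)([C@@H]3OC(=O)C[C@@H]3C)O4)c2OC)O1 | intermediate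
24 | (2R,2′R)-bis(chroman-4-one) analogue of 23 (C4 and C4′ ketones) | CC(C)(C)[Si](C)(C)OC[C@@]1([C@@H]5OC(=O)C[C@@H]5C)CC(=O)c2c(ccc(-c3ccc4c(c3OC)C(=O)C[C@@](CO[Si](C)(C)C(C)(C)C)([C@@H]3OC(=O)C[C@@H]3C)O4)c2OC)O1 | intermediate
25 | (2R,2′R)-2,2′-bis(hydroxymethyl) diketone bis-lactone | OC[C@@]1([C@@H]5OC(=O)C[C@@H]5C)CC(=O)c2c(ccc(-c3ccc4c(c3OC)C(=O)C[C@@](CO)([C@@H]3OC(=O)C[C@@H]3C)O4)c2OC)O1 | intermediate
26 | (2S,2′S)-2,2′-dicarboxylic acid diketone bis-lactone | OC(=O)[C@@]1([C@@H]5OC(=O)C[C@@H]5C)CC(=O)c2c(ccc(-c3ccc4c(c3OC)C(=O)C[C@@](C(=O)O)([C@@H]3OC(=O)C[C@@H]3C)O4)c2OC)O1 | intermediate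
27 | dimethyl (2S,2′S)-5,5′-dimethoxy-2,2′-bis[(2R,3S)-3-methyl-5-oxooxolan-2-yl]-4,4′-dioxo-6,6′-bichroman-2,2′-dicarboxylate | COC(=O)[C@@]1([C@@H]5OC(=O)C[C@@H]5C)CC(=O)c2c(ccc(-c3ccc4c(c3OC)C(=O)C[C@@](C(=O)OC)([C@@H]3OC(=O)C[C@@H]3C)O4)c2OC)O1 | intermediate
28 | 5,5′-dihydroxy analogue of 27 (symmetrical bis-lactone) | COC(=O)[C@@]1([C@@H]5OC(=O)C[C@@H]5C)CC(=O)c2c(ccc(-c3ccc4c(c3O)C(=O)C[C@@](C(=O)OC)([C@@H]3OC(=O)C[C@@H]3C)O4)c2O)O1 | intermediate
29 | CNP0517857.1: 28 with one lactone opened to the (1R,2S)-3-carboxy-1-hydroxy-2-methylpropyl chain; both C2 centres (S) | COC(=O)[C@@]1([C@H](O)[C@@H](C)CC(=O)O)CC(=O)c2c(ccc(-c3ccc4c(c3O)C(=O)C[C@@](C(=O)OC)([C@@H]3OC(=O)C[C@@H]3C)O4)c2O)O1 | target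

**Totals.** 20 steps in all. Longest linear sequence: 17 steps (steps 1–8, then 12–20); the biaryl branch (steps 9–11) joins at step 12.

**Steps most likely to fail**

Step 7. The branched substituent cis to the hydroxymethyl group crowds the loaded titanium–tartrate complex, so oxygen transfer may be slow and unselective background epoxidation may erode the facial selectivity. The fallback sets out from 11 and returns at 13. Alcohol 11 is silylated first (TBSCl, imidazole) to the silyl ether F1. F1 is then epoxidised with the dioxirane of the D-fructose-derived ketone 1,2:4,5-di-O-isopropylidene-β-D-erythro-2,3-hexodiulo-2,6-pyranose (Shi epoxidation; KHSO5 as the triple salt 2KHSO5·KHSO4·K2SO4, K2CO3 buffer, MeCN/dimethoxymethane/H2O, 0 °C). This reagent-controlled epoxidation of trisubstituted alkenes needs no free hydroxyl. Its spiro transition-state model, with the olefinic hydrogen in the hindered quadrant, predicts oxygen delivery to the same face, and the bromoalkene is too electron-poor to react. This should give 13 directly.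

Step 12. Reductive elimination at the doubly ortho-substituted aryl–palladium centre may be slow, so protodezincation and zinc-halide-promoted opening of the epoxide in the costly partner may compete and leave mono-coupled material. The fallback sets out from 17 (through 19) and returns at 20; it forms the hindered aryl–vinyl bonds with a cheap, robust partner and installs the epoxides afterwards. Reagent 19 is coupled under the same Negishi conditions with excess (2-bromoallyloxy)(tert-butyl)dimethylsilane to the bis(2-arylallyl silyl ether) F2. TBAF gives the bis(allylic alcohol) F3. MsCl/Et3N followed by LiBr gives the bis(2-arylallyl bromide) F4, with the phenols still masked so that no benzofuran can form. Two-fold Stille coupling of F4 with stannane 9 (Pd2(dba)3, P(2-furyl)3) gives the bis(Z-allylic alcohol) F5. Two-fold asymmetric epoxidation as in step 7 gives the bis(epoxy alcohol) F6, and silylation as in step 8 gives 20.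

Step 14. The cascade must run twice in one molecule; ionisation of one tertiary epoxide carbon ahead of phenol attack (loss of inversion, elimination, hydride shift), or acid-induced migration of an exocyclic double bond in the arm that has already cyclised, would give mixtures that are hard to separate. The fallback sets out from 13 and returns at 23; it runs the same ring closures once per molecule and forms the biaryl bond last. 4-Chloro-3-methoxyphenol is protected (3,4-dihydro-2H-pyran, pyridinium p-toluenesulfonate) as the acetal F7. F7 is lithiated between its two oxygen substituents (s-BuLi, TMEDA, −78 °C), transmetalated with ZnCl2 and coupled with 13 (Pd(PPh3)4, which leaves the aryl chloride alone) to the monomeric aryl epoxy ester F8. Pyridinium p-toluenesulfonate in MeOH frees the phenol F9, and camphorsulfonic acid in CH2Cl2 gives the monomeric 6-chloro-4-methylenechroman lactone F10, which can be purified as a single arm. Nickel-mediated reductive homocoupling of the aryl chloride (NiCl2(PPh3)2, PPh3, Zn, DMF, 60 °C) then gives 23.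

**Further compounds**

F1 | step 7 | methyl (3S,4Z)-7-bromo-5-({[tert-butyl(dimethyl)silyl]oxy}methyl)-3-methylocta-4,7-dienoate | CC(C)(C)[Si](C)(C)OC/C(=C\[C@@H](C)CC(=O)OC)CC(Br)=C
F2 | step 12 | 17 carrying at C3 and C3′ a 3-{[tert-butyl(dimethyl)silyl]oxy}prop-1-en-2-yl group | COc1c(C(=C)CO[Si](C)(C)C(C)(C)C)c(OC2CCCCO2)ccc1-c1ccc(OC2CCCCO2)c(C(=C)CO[Si](C)(C)C(C)(C)C)c1OC
F3 | step 12 | 17 carrying at C3 and C3′ a 3-hydroxyprop-1-en-2-yl group | COc1c(C(=C)CO)c(OC2CCCCO2)ccc1-c1ccc(OC2CCCCO2)c(C(=C)CO)c1OC
F4 | step 12 | 17 carrying at C3 and C3′ a 3-bromoprop-1-en-2-yl group | COc1c(C(=C)CBr)c(OC2CCCCO2)ccc1-c1ccc(OC2CCCCO2)c(C(=C)CBr)c1OC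
F5 | step 12 | bis(Z-allylic alcohol): 17 carrying at C3 and C3′ the CH2=C–CH2–C(CH2OH)=CH–(S)-CH(CH3)CH2CO2Me arm, CH2OH cis to the chain | COc1c(C(=C)C/C(CO)=C/[C@@H](C)CC(=O)OC)c(OC2CCCCO2)ccc1-c1ccc(OC2CCCCO2)c(C(=C)C/C(CO)=C/[C@@H](C)CC(=O)OC)c1OC
F6 | step 12 | bis(epoxy alcohol): 20 with free hydroxymethyl groups in place of the silyl ethers | COc1c(C(=C)C[C@@]2(CO)O[C@@H]2[C@@H](C)CC(=O)OC)c(OC3CCCCO3)ccc1-c1ccc(OC3CCCCO3)c(C(=C)C[C@@]2(CO)O[C@@H]2[C@@H](C)CC(=O)OC)c1OC
F7 | step 14 | 2-(4-chloro-3-methoxyphenoxy)oxane | COc1cc(OC2CCCCO2)ccc1Cl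
F8 | step 14 | monomeric aryl epoxy ester: F7 carrying between its oxygen substituents the 2-arylallyl epoxy ester arm of 20 | COc1c(C(=C)C[C@@]2(CO[Si](C)(C)C(C)(C)C)O[C@@H]2[C@@H](C)CC(=O)OC)c(OC3CCCCO3)ccc1Cl
F9 | step 14 | free phenol of F8 | COc1c(C(=C)C[C@@]2(CO[Si](C)(C)C(C)(C)C)O[C@@H]2[C@@H](C)CC(=O)OC)c(O)ccc1Cl
F10 | step 14 | (2R)-6-chloro-5-methoxy-4-methylene-2-({[tert-butyl(dimethyl)silyl]oxy}methyl)-2-[(2R,3S)-3-methyl-5-oxooxolan-2-yl]chroman | CC(C)(C)[Si](C)(C)OC[C@@]1([C@@H]2OC(=O)C[C@@H]2C)CC(=C)c3c(OC)c(Cl)ccc3O1
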